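Each piperidine (ring A on the eleven-methylene arm, ring B on the ten-methylene arm) is cut first at C4–C5 and then at N1–C6. This leaves two copies of an alanine-derived amino alkene (N1, C2, C3, C4) and one C29 chain holding C5, C6, the masked enal, C6' and C5'.
Enabling feature: N1 lies between two secondary carbons, C2 (methyl) and C6 (chain), and C6 is bonded to C5. C6 can therefore be made as the substituted end of an allyl unit C6–C5=CH2 attacked by nitrogen; a vinyl group on C3 supplies C4, and C4–C5 is then the only ring bond missing.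
Chain: ozonolysis of methyl erucate gives a C13 aldehyde ester. Its self-aldol condensation sets the (E)-2-alkylenal and the 11/10 methylene pattern in one operation; the enal is kept as a dioxolane while both esters are extended to (E)-allylic methyl carbonates.
Forward order: the three fragments are joined through two C–N bonds, rings A and B close together by double metathesis, diimide saturates C4=C5, and aqueous acid removes the silyl ethers and the acetal at once.
Stereochemistry: C2 comes from L-alanine, C3 from a catalyst-controlled transfer hydrogenation of an ynone, C6 from the chiral iridium phosphoramidite catalyst, and the alkene geometry from the thermodynamics of the condensation.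

Key step: step 13

Assumption: the (Sa,Sc,Sc) ligand is taken to give the (R)-amine from an (E)-alkyl-substituted allyl carbonate, the usual sense of induction for this catalyst family. If a trial on a simple monocarbonate shows the opposite sense, the mirror-image ligand is used and nothing else changes.

Step 1
Reactants: 1 N-Boc-L-alanine N-methoxy-N-methylamide; 2 trimethylsilylacetylene
Product: 4 tert-butyl N-[(2S)-3-oxo-5-(trimethylsilyl)pent-4-yn-2-yl]carbamate, via lithium trimethylsilylacetylide 3 (not isolated)
Conditions: 2 (2.6 equiv), n-BuLi (2.5 equiv), THF, −78 °C; 1, −78 → −20 °C; poured into cold 1 M HCl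
Reagents that add atoms: trimethylsilylacetylene (reactant 2), C#C[Si](C)(C)C
Why: Weinreb ketone synthesis: the first equivalent of acetylide removes the carbamate N–H, which guards C2 against enolisation, and the chelated tetrahedral adduct survives until the acidic quench, so only one addition occurs and the released hydroxylamine is protonated before it can add to the ynone.

Step 2
Reactants: 4 tert-butyl N-[(2S)-3-oxo-5-(trimethylsilyl)pent-4-yn-2-yl]carbamate
Product: 5 tert-butyl N-[(2S,3S)-3-hydroxy-5-(trimethylsilyl)pent-4-yn-2-yl]carbamate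
Conditions: Ru[(R,R)-TsNCHPhCHPhNH](p-cymene) (1 mol %), i-PrOH, 25 °C
Reagents that add atoms: none
Why: Noyori asymmetric transfer hydrogenation of an alkynyl ketone: the ruthenium hydride/amine pair passes hydride and proton to the carbonyl through a six-membered transition state in which the alkyne sits next to the arene ligand, so the (R,R) catalyst sets the carbinol carbon (later C3) as S, syn to the carbamate carbon, by catalyst control and without touching the triple bond or C2.

Step 3
Reactants: 5 tert-butyl N-[(2S,3S)-3-hydroxy-5-(trimethylsilyl)pent-4-yn-2-yl]carbamate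
Product: 6 tert-butyl N-[(2S,3S)-3-hydroxypent-4-yn-2-yl]carbamate
Conditions: K2CO3 (0.2 equiv), MeOH, 0 → 25 °C
Reagents that add atoms: none
Why: Base-catalysed protodesilylation of an alkynylsilane: methoxide attacks silicon and the acetylide leaves and is protonated, under conditions too mild to close an oxazolidinone or disturb either stereocentre.

Step 4
Reactants: 6 tert-butyl N-[(2S,3S)-3-hydroxypent-4-yn-2-yl]carbamate
Product: 7 tert-butyl N-[(2S,3S)-3-hydroxypent-4-en-2-yl]carbamate
Conditions: H2 (1 atm), Pd/CaCO3 poisoned with Pb(OAc)2, quinoline, EtOAc, 25 °C, stopped after one equivalent of H2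
Reagents that add atoms: none
Why: Lindlar semihydrogenation: the poisoned palladium surface binds the terminal alkyne far better than the alkene it releases, so the reduction stops at the vinyl group and the allylic C–O bond is kept.

Step 5
Reactants: 7 tert-butyl N-[(2S,3S)-3-hydroxypent-4-en-2-yl]carbamate
Product: 10 (3S,4S)-4-amino-3-(tert-butyldimethylsilyloxy)pent-1-ene, via O-silylated Boc carbamate 8 (not isolated), via silyl carbamate 9 (not isolated)
Conditions: TBSOTf (2.5 equiv), 2,6-lutidine (4 equiv), CH2Cl2, 0 → 25 °C; then MeOH, 25 °C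
Reagents that add atoms: tert-butyldimethylsilyl triflate, CC(C)(C)[Si](C)(C)OS(=O)(=O)C(F)(F)F
Why: Silyl triflate chemistry in two stages: the alcohol is silylated first at 0 °C, further TBSOTf converts the tert-butyl carbamate into the silyl carbamate with loss of isobutene, and methanol cleaves that to the free amine and CO2 while the secondary silyl ether and both stereocentres stay as they are.

Step 6
Reactants: 11 methyl erucate (methyl (13Z)-docos-13-enoate)
Product: 13 methyl 13-oxotridecanoate, via secondary ozonide 12 (not isolated)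
Conditions: O3, CH2Cl2, −78 °C; Me2S, −78 → 25 °C
Reagents that add atoms: ozone, [O-][O+]=O
Why: Criegee ozonolysis with reductive work-up: the only alkene of 11 passes through cycloaddition, cycloreversion and recombination to the ozonide, dimethyl sulfide reduces this to two aldehydes, and the lighter nonanal is removed by distillation.

Step 7
Reactants: 13 methyl 13-oxotridecanoate (two molecules)
Product: 14 dimethyl (12E)-12-formylpentacos-12-enedioate
Conditions: pyrrolidine (10 mol %), PhCO2H (10 mol %), toluene, 25 → 60 °C
Reagents that add atoms: none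
Why: Amine-catalysed self-aldol condensation (enamine adds to iminium, then elimination): only one aldehyde is present, so a single constitution can form, the methyl esters are inert to the buffered catalyst, and allylic 1,3-strain makes the isomer with the chain trans to the formyl group (E) the stable one.

Step 8
Reactants: 14 dimethyl (12E)-12-formylpentacos-12-enedioate
Product: 15 dimethyl (12E)-12-(1,3-dioxolan-2-yl)pentacos-12-enedioate
Conditions: TMSOCH2CH2OTMS (1.5 equiv), TMSOTf (5 mol %), CH2Cl2, −78 → −20 °C; pyridine quench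
Reagents that add atoms: 1,2-bis(trimethylsilyloxy)ethane, C[Si](C)(C)OCCO[Si](C)(C)C
Why: Noyori acetalisation: formation of hexamethyldisiloxane drives the aprotic exchange at low temperature, which acetalises enals without moving or isomerising the double bond and without transesterifying the methyl esters.

Step 9
Reactants: 15 dimethyl (12E)-12-(1,3-dioxolan-2-yl)pentacos-12-enedioate
Product: 16 (12E)-12-(1,3-dioxolan-2-yl)pentacos-12-enedial
Conditions: i-Bu2AlH (2.2 equiv), toluene, −78 °C; MeOH, then aq. potassium sodium tartrate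
Reagents that add atoms: none
Why: Partial ester reduction with diisobutylaluminium hydride: at −78 °C in toluene each tetrahedral aluminium hemiacetal persists until the quench, so both esters stop at the aldehyde while the dioxolane and the trisubstituted alkene are not attacked.

Step 10
Reactants: 16 (12E)-12-(1,3-dioxolan-2-yl)pentacos-12-enedial; 17 triethyl phosphonoacetate
Product: 19 diethyl (2E,14E,27E)-14-(1,3-dioxolan-2-yl)nonacosa-2,14,27-trienedioate, via sodium triethyl phosphonoacetate 18 (not isolated)
Conditions: 17 (2.4 equiv), NaH (2.3 equiv), THF, 0 °C; 16, 0 → 25 °C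
Reagents that add atoms: triethyl phosphonoacetate (reactant 17), CCOC(=O)CP(=O)(OCC)OCC
Why: Horner–Wadsworth–Emmons olefination at both ends: the stabilised phosphonate anion adds reversibly to the unbranched aldehydes and eliminates through the less crowded oxaphosphetane to the E-enoates, the geometry the iridium catalyst needs later.

Step 11
Reactants: 19 diethyl (2E,14E,27E)-14-(1,3-dioxolan-2-yl)nonacosa-2,14,27-trienedioate
Product: 20 (2E,14E,27E)-14-(1,3-dioxolan-2-yl)nonacosa-2,14,27-triene-1,29-diol
Conditions: i-Bu2AlH (4.6 equiv), CH2Cl2, −78 °C; aq. potassium sodium tartrate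
Reagents that add atoms: none
Why: 1,2-Reduction of conjugated esters with diisobutylaluminium hydride: the electrophilic hydride reduces the carbonyl groups only, keeps the E-alkenes, and at −78 °C leaves the allylic dioxolane closed.

Step 12
Reactants: 20 (2E,14E,27E)-14-(1,3-dioxolan-2-yl)nonacosa-2,14,27-triene-1,29-diol
Product: 21 (2E,14E,27E)-14-(1,3-dioxolan-2-yl)nonacosa-2,14,27-triene-1,29-diyl dimethyl biscarbonate
Conditions: ClCO2Me (3 equiv), pyridine (4 equiv), CH2Cl2, 0 °C
Reagents that add atoms: methyl chloroformate, COC(=O)Cl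
Why: O-Acylation of two unhindered primary allylic alcohols with a chloroformate under pyridine catalysis, which installs the leaving group that later supplies its own base (methoxide) on ionisation.

Step 13
Reactants: 21 (2E,14E,27E)-14-(1,3-dioxolan-2-yl)nonacosa-2,14,27-triene-1,29-diyl dimethyl biscarbonate; 10 (3S,4S)-4-amino-3-(tert-butyldimethylsilyloxy)pent-1-ene (two molecules react)
Product: 22 2-[(3R,14E,27R)-3,27-bis{[(2S,3S)-3-(tert-butyldimethylsilyloxy)pent-4-en-2-yl]amino}nonacosa-1,14,28-trien-14-yl]-1,3-dioxolane
Conditions: [Ir(cod)Cl]2 (4 mol %), (Sa,Sc,Sc)-O,O'-(1,1'-binaphthalene-2,2'-diyl) N,N-bis(1-phenylethyl)phosphoramidite (8 mol %), n-PrNH2, THF, 50 °C, then evaporated; 21, 10 (2.5 equiv), THF, 25 → 40 °C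
Reagents that add atoms: none
Why: This is an iridium-catalysed, branched-selective asymmetric allylic amination run at both chain ends in one flask: the cyclometalated phosphoramidite complex of monovalent iridium expels each methyl carbonate with inversion to give a cationic allyl complex of trivalent iridium (CO2 and methoxide are released), and the NH2 group of 10 then bonds to the alkyl-bearing allyl carbon on the face turned away from the metal, forming N1–C6 and N1'–C6' and leaving a vinyl group on each C6. The closest known reaction type is the amination of (E)-alkyl-substituted allyl methyl carbonates by primary amines, alpha-branched ones included, with this catalyst family, followed by metathesis to 2,6-disubstituted azacycles. No ring closes in this step; it only assembles the two 5-aza-1,7-diene units that close in step 14. Both new stereocentres, C6 and C6', are fixed as R (chain cis to the C2 methyl group in the later ring) by the ligand, because the metallacycle leaves one allyl face and one allyl orientation open; C2 and C3 of 10 exert at most a small matched or mismatched effect, and since 10 is a single enantiomer any wrong-face product is a diastereomer that chromatography can remove. The step needs branched over linear attack, a stop after one allylation per nitrogen, and inert bystander alkenes: the first comes from the catalyst acting on the geometrically pure E-carbonates of step 10, the second from the new secondary amine carrying a branched carbon on either side, and the third because neither the dioxolane-bearing trisubstituted alkene nor the allylic silyl ether offers a group that iridium can ionise.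

Step 14
Reactants: 22 2-[(3R,14E,27R)-3,27-bis{[(2S,3S)-3-(tert-butyldimethylsilyloxy)pent-4-en-2-yl]amino}nonacosa-1,14,28-trien-14-yl]-1,3-dioxolane
Product: 25 2-{(11E)-1,23-bis[(2S,3S,6R)-3-(tert-butyldimethylsilyloxy)-2-methyl-1,2,3,6-tetrahydropyridin-6-yl]tricos-11-en-11-yl}-1,3-dioxolane, via bis(ammonium mesylate) 23 (not isolated), via bis(tetrahydropyridinium mesylate) 24 (not isolated)
Conditions: MsOH (2.0 equiv), CH2Cl2, 0 °C; second-generation Grubbs catalyst RuCl2(=CHPh)(PCy3)(SIMes) (10 mol %), CH2Cl2 (5 mM), 40 °C; 1 M NaOH wash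
Reagents that add atoms: none
Why: Double ring-closing metathesis of ammonium salts: protonation keeps both nitrogen lone pairs off ruthenium, each 5-aza-1,7-diene closes its C4=C5 bond to a six-membered ring much faster than any cross or macrocyclic metathesis at this dilution, the trisubstituted central alkene does not engage the carbene, and a dialkylammonium mesylate in dry CH2Cl2 is too weak an acid to open the dioxolane or the silyl ethers.

Step 15
Reactants: 25 2-{(11E)-1,23-bis[(2S,3S,6R)-3-(tert-butyldimethylsilyloxy)-2-methyl-1,2,3,6-tetrahydropyridin-6-yl]tricos-11-en-11-yl}-1,3-dioxolane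
Product: 26 2-{(11E)-1,23-bis[(2S,3S,6R)-3-(tert-butyldimethylsilyloxy)-2-methylpiperidin-6-yl]tricos-11-en-11-yl}-1,3-dioxolane
Conditions: 2,4,6-triisopropylbenzenesulfonyl hydrazide (in portions until 25 is consumed), Et3N, ClCH2CH2Cl, 50 °C
Reagents that add atoms: none
Why: Diimide reduction: HN=NH released from the sulfonyl hydrazide transfers two hydrogens in a concerted syn fashion, at a rate that falls steeply with each added alkene substituent, so the two cis-disubstituted ring alkenes should react ahead of the trisubstituted, dioxolane-flanked central alkene and no allylic C–O or C–N bond can be hydrogenolysed.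

Step 16
Reactants: 26 2-{(11E)-1,23-bis[(2S,3S,6R)-3-(tert-butyldimethylsilyloxy)-2-methylpiperidin-6-yl]tricos-11-en-11-yl}-1,3-dioxolane
Product: 28 (2E)-2-{10-[(2R,5S,6S)-5-hydroxy-6-methylpiperidin-2-yl]decyl}-14-[(2R,5S,6S)-5-hydroxy-6-methylpiperidin-2-yl]tetradec-2-enal (CNP0177491.1), via target bis(hydrochloride) 27 (not isolated)
Conditions: 3 M aq. HCl, THF, 25 → 45 °C; then cold aq. Na2CO3, CH2Cl2 extraction
Reagents that add atoms: water, O
Why: Acid hydrolysis of the allylic acetal and of both silyl ethers in one operation: the amines are held as ammonium ions while the enal is released, the E-enal is the stable isomer so its geometry is kept, no stereocentre is acid-labile, and mild base then frees a diamine whose hindered nitrogens coexist with the alpha-branched enal.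

Compound list
1 | N-Boc-L-alanine N-methoxy-N-methylamide | C[C@H](NC(=O)OC(C)(C)C)C(=O)N(C)OC | starting material
2 | trimethylsilylacetylene | C#C[Si](C)(C)C | starting material
3 | lithium trimethylsilylacetylide | [Li]C#C[Si](C)(C)C | intermediate
4 | tert-butyl N-[(2S)-3-oxo-5-(trimethylsilyl)pent-4-yn-2-yl]carbamate | C[C@H](NC(=O)OC(C)(C)C)C(=O)C#C[Si](C)(C)C | intermediate
5 | tert-butyl N-[(2S,3S)-3-hydroxy-5-(trimethylsilyl)pent-4-yn-2-yl]carbamate | C[C@H](NC(=O)OC(C)(C)C)[C@@H](O)C#C[Si](C)(C)C | intermediate
6 | tert-butyl N-[(2S,3S)-3-hydroxypent-4-yn-2-yl]carbamate | C[C@H](NC(=O)OC(C)(C)C)[C@@H](O)C#C | intermediate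
7 | tert-butyl N-[(2S,3S)-3-hydroxypent-4-en-2-yl]carbamate | C[C@H](NC(=O)OC(C)(C)C)[C@@H](O)C=C | intermediate
8 | tert-butyl N-[(2S,3S)-3-(tert-butyldimethylsilyloxy)pent-4-en-2-yl]carbamate | C[C@H](NC(=O)OC(C)(C)C)[C@@H](O[Si](C)(C)C(C)(C)C)C=C | intermediate
9 | tert-butyldimethylsilyl N-[(2S,3S)-3-(tert-butyldimethylsilyloxy)pent-4-en-2-yl]carbamate | C[C@H](NC(=O)O[Si](C)(C)C(C)(C)C)[C@@H](O[Si](C)(C)C(C)(C)C)C=C | intermediate
10 | (3S,4S)-4-amino-3-(tert-butyldimethylsilyloxy)pent-1-ene | C[C@H](N)[C@@H](O[Si](C)(C)C(C)(C)C)C=C | intermediate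
11 | methyl erucate | CCCCCCCC/C=C\CCCCCCCCCCCC(=O)OC | starting material
12 | secondary ozonide of methyl erucate (3-octyl-5-(12-methoxy-12-oxododecyl)-1,2,4-trioxolane) | CCCCCCCCC1OOC(CCCCCCCCCCCC(=O)OC)O1 | intermediate
13 | methyl 13-oxotridecanoate | O=CCCCCCCCCCCCC(=O)OC | intermediate
14 | dimethyl (12E)-12-formylpentacos-12-enedioate | COC(=O)CCCCCCCCCCC/C=C(/C=O)CCCCCCCCCCC(=O)OC | intermediate
15 | dimethyl (12E)-12-(1,3-dioxolan-2-yl)pentacos-12-enedioate | COC(=O)CCCCCCCCCCC/C=C(/C1OCCO1)CCCCCCCCCCC(=O)OC | intermediate
16 | (12E)-12-(1,3-dioxolan-2-yl)pentacos-12-enedial | O=CCCCCCCCCCCCC/C=C(/C1OCCO1)CCCCCCCCCCC=O | intermediate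
17 | triethyl phosphonoacetate | CCOC(=O)CP(=O)(OCC)OCC | starting material
18 | sodium triethyl phosphonoacetate | CCOC(=O)[CH-]P(=O)(OCC)OCC.[Na+] | intermediate
19 | diethyl (2E,14E,27E)-14-(1,3-dioxolan-2-yl)nonacosa-2,14,27-trienedioate | CCOC(=O)/C=C/CCCCCCCCCCC/C=C(/C1OCCO1)CCCCCCCCCC/C=C/C(=O)OCC | intermediate
20 | (2E,14E,27E)-14-(1,3-dioxolan-2-yl)nonacosa-2,14,27-triene-1,29-diol | OC/C=C/CCCCCCCCCCC/C=C(/C1OCCO1)CCCCCCCCCC/C=C/CO | intermediate
21 | (2E,14E,27E)-14-(1,3-dioxolan-2-yl)nonacosa-2,14,27-triene-1,29-diyl dimethyl biscarbonate | COC(=O)OC/C=C/CCCCCCCCCCC/C=C(/C1OCCO1)CCCCCCCCCC/C=C/COC(=O)OC | intermediate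
22 | 2-[(3R,14E,27R)-3,27-bis{[(2S,3S)-3-(tert-butyldimethylsilyloxy)pent-4-en-2-yl]amino}nonacosa-1,14,28-trien-14-yl]-1,3-dioxolane | C=C[C@H](O[Si](C)(C)C(C)(C)C)[C@H](C)N[C@@H](C=C)CCCCCCCCCCC/C=C(/C1OCCO1)CCCCCCCCCC[C@H](C=C)N[C@@H](C)[C@@H](O[Si](C)(C)C(C)(C)C)C=C | intermediate
23 | bis(methanesulfonate) salt of 22 | C=C[C@H](O[Si](C)(C)C(C)(C)C)[C@H](C)[NH2+][C@@H](C=C)CCCCCCCCCCC/C=C(/C1OCCO1)CCCCCCCCCC[C@H](C=C)[NH2+][C@@H](C)[C@@H](O[Si](C)(C)C(C)(C)C)C=C.CS(=O)(=O)[O-].CS(=O)(=O)[O-] | intermediate
24 | bis(methanesulfonate) salt of 25 | C[C@@H]1[NH2+][C@H](CCCCCCCCCCC/C=C(/C3OCCO3)CCCCCCCCCC[C@@H]2C=C[C@H](O[Si](C)(C)C(C)(C)C)[C@H](C)[NH2+]2)C=C[C@@H]1O[Si](C)(C)C(C)(C)C.CS(=O)(=O)[O-].CS(=O)(=O)[O-] | intermediate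
25 | 2-{(11E)-1,23-bis[(2S,3S,6R)-3-(tert-butyldimethylsilyloxy)-2-methyl-1,2,3,6-tetrahydropyridin-6-yl]tricos-11-en-11-yl}-1,3-dioxolane | C[C@@H]1N[C@H](CCCCCCCCCCC/C=C(/C3OCCO3)CCCCCCCCCC[C@@H]2C=C[C@H](O[Si](C)(C)C(C)(C)C)[C@H](C)N2)C=C[C@@H]1O[Si](C)(C)C(C)(C)C | intermediate
26 | 2-{(11E)-1,23-bis[(2S,3S,6R)-3-(tert-butyldimethylsilyloxy)-2-methylpiperidin-6-yl]tricos-11-en-11-yl}-1,3-dioxolane | C[C@@H]1N[C@H](CCCCCCCCCCC/C=C(/C3OCCO3)CCCCCCCCCC[C@@H]2CC[C@H](O[Si](C)(C)C(C)(C)C)[C@H](C)N2)CC[C@@H]1O[Si](C)(C)C(C)(C)C | intermediate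
27 | bis(hydrochloride) of the target | C[C@@H]1[NH2+][C@H](CCCCCCCCCCC/C=C(/C=O)CCCCCCCCCC[C@@H]2CC[C@H](O)[C@H](C)[NH2+]2)CC[C@@H]1O.[Cl-].[Cl-] | intermediate
28 | (2E)-2-{10-[(2R,5S,6S)-5-hydroxy-6-methylpiperidin-2-yl]decyl}-14-[(2R,5S,6S)-5-hydroxy-6-methylpiperidin-2-yl]tetradec-2-enal (CNP0177491.1) | C[C@@H]1N[C@H](CCCCCCCCCCC/C=C(/C=O)CCCCCCCCCC[C@@H]2CC[C@H](O)[C@H](C)N2)CC[C@@H]1O | target

Total step count: 16.
Longest linear sequence: 11 steps (steps 6 to 16, from methyl erucate). The amine branch (steps 1 to 5) joins at step 13.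

Steps most likely to fail

Step 13. The nitrogen of 10 is crowded by its own alpha-branch and by the neighbouring silyl ether. The double substitution may therefore stall after one end has reacted, and slow turnover may let linear attack gain ground.
- The fallback sets out from 7. The Boc group is removed with HCl in dioxane and the salt is free-based to give (3S,4S)-4-aminopent-1-en-3-ol F1, a much smaller nucleophile.
- F1 is allylated with 21 under the same iridium catalyst. The amine reacts while the neutral hydroxyl group does not, giving the bis(amino alcohol) 2-[(3R,14E,27R)-3,27-bis{[(2S,3S)-3-hydroxypent-4-en-2-yl]amino}nonacosa-1,14,28-trien-14-yl]-1,3-dioxolane F2.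
- Silylation is moved behind the C–N bond formation: TBSOTf and 2,6-lutidine cap both hydroxyl groups, and the route is rejoined at 22.

Step 15. Hydrogen transfer to ring alkenes that carry a substituent on each allylic carbon may be slow. The excess of diimide then needed may begin to saturate the central alkene.
- The fallback sets out from 25, which is reprotonated with MsOH to 24.
- 24 is hydrogenated with H2 (1 atm) and RhCl(PPh3)3 in benzene/EtOH. This reduction is gated by coordination of the alkene to rhodium, so a trisubstituted alkene is largely shut out and the ammonium form cannot bind the metal.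
- This gives the saturated bis(piperidinium mesylate) F3, and a 1 M NaOH wash returns to 26.

Step 14. The alkene next to the ammonium centre is electron-poor and hindered. The second ring closure may lag, the catalyst may decay, and ruthenium hydrides may shift the terminal alkenes.
- The fallback sets out from 22 and replaces protonation by a covalent mask. Trifluoroacetic anhydride and pyridine give the bis(trifluoroacetamide) F4, in which allylic 1,3-strain about the amide pushes both alkenyl arms to the same side.
- Ring-closing metathesis with the same ruthenium carbene gives the bis(N-trifluoroacetyl-tetrahydropyridine) F5.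
- K2CO3 in MeOH removes the acyl groups and returns to 25.

Further compounds
F1 | step 13 | (3S,4S)-4-aminopent-1-en-3-ol | C[C@H](N)[C@@H](O)C=C
F2 | step 13 | 2-[(3R,14E,27R)-3,27-bis{[(2S,3S)-3-hydroxypent-4-en-2-yl]amino}nonacosa-1,14,28-trien-14-yl]-1,3-dioxolane | C=C[C@H](O)[C@H](C)N[C@@H](C=C)CCCCCCCCCCC/C=C(/C1OCCO1)CCCCCCCCCC[C@H](C=C)N[C@@H](C)[C@@H](O)C=C
F3 | step 15 | bis(methanesulfonate) salt of 26 | C[C@@H]1[NH2+][C@H](CCCCCCCCCCC/C=C(/C3OCCO3)CCCCCCCCCC[C@@H]2CC[C@H](O[Si](C)(C)C(C)(C)C)[C@H](C)[NH2+]2)CC[C@@H]1O[Si](C)(C)C(C)(C)C.CS(=O)(=O)[O-].CS(=O)(=O)[O-]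
F4 | step 14 | N,N'-bis(trifluoroacetyl) derivative of 22 | C=C[C@H](O[Si](C)(C)C(C)(C)C)[C@H](C)N(C(=O)C(F)(F)F)[C@@H](C=C)CCCCCCCCCCC/C=C(/C1OCCO1)CCCCCCCCCC[C@H](C=C)N(C(=O)C(F)(F)F)[C@@H](C)[C@@H](O[Si](C)(C)C(C)(C)C)C=C
F5 | step 14 | N,N'-bis(trifluoroacetyl) derivative of 25 | C[C@@H]1N(C(=O)C(F)(F)F)[C@H](CCCCCCCCCCC/C=C(/C3OCCO3)CCCCCCCCCC[C@@H]2C=C[C@H](O[Si](C)(C)C(C)(C)C)[C@H](C)N2C(=O)C(F)(F)F)C=C[C@@H]1O[Si](C)(C)C(C)(C)C
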